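**Retrosynthetic overview**

- The strategy rests on the benzene ring C1'–C6': oxygens at C2' (OH), C4' (OH) and C6' (OMe) alternate with carbon groups at C1' (bridging CH2), C3' (prenyl) and C5' (acyl), and the three oxygens must be told apart.
- Last bond, pyrone C3–CH2: the 4-hydroxypyrone 23 captures the o-quinone methide 28 made from the hexasubstituted o-hydroxybenzyl alcohol 27.
- C5' acyl: photo-Fries shift from the 4'-O ester; the only stereocentre is bought as (R)-2-methylbutanoic acid 24.
- Benzene ring: cyclobutenone 7 plus siloxyalkyne 13. C4'-OH comes from the ring carbonyl, C3'/C2'-OTIPS from the alkyne, C6'-OMe and C1' from the enol ether carbons, and C5'-H from the ring CH2.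
- Ring order: cyclobutenone (step 3, sacrificed), benzene ring (step 7), pyrone ring made separately (step 9) and joined last (step 13).

Key step: step 7

Remark on the chemistry: the benzene ring is numbered C1'–C6' from the carbon bearing the bridging CH2, and the pyrone O1, C2–C6. The stereocentre of the target is R, and 24 is assumed to be available in high enantiomeric purity.

**Route**

Step 1
Reactants: 1 trichloroethylene
Product: 2 (E)-1,2-dichloro-1-methoxyethene
Conditions: KOMe (1.1 equiv), MeOH (cat.), THF, −40 °C → rt, under N2; short-path distillation behind a shield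
Reagents that add atoms: potassium methoxide, [K+].[O-]C
Why: Methoxide eliminates HCl to give transient dichloroacetylene, to which methanol adds anti, a net vinylic substitution that is the standard trichloroethylene entry to alkoxyacetylene precursors.

Step 2
Reactants: 2 (E)-1,2-dichloro-1-methoxyethene
Product: 5 tert-butyl[(3-methoxyprop-2-yn-1-yl)oxy]dimethylsilane, via lithium methoxyacetylide 3 (not isolated), via lithium 3-methoxyprop-2-yn-1-olate 4 (not isolated)
Conditions: n-BuLi (2.1 equiv), THF, −78 → −40 °C; (CH2O)n, −78 °C → rt; TBSCl, DMAP (cat.), 0 °C → rt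
Reagents that add atoms: formaldehyde (as paraformaldehyde), C=O; tert-butyldimethylsilyl chloride, CC(C)(C)[Si](C)(C)Cl
Why: Dehydrochlorination and chlorine–lithium exchange give the lithium alkoxyacetylide (Greene-type ynol ether synthesis), which adds to formaldehyde, and silylating the lithium alkoxide in the same flask avoids handling the acid-labile free ynol ether alcohol.

Step 3
Reactants: 5 tert-butyl[(3-methoxyprop-2-yn-1-yl)oxy]dimethylsilane
Product: 6 2-{[(tert-butyldimethylsilyl)oxy]methyl}-4,4-dichloro-3-methoxycyclobut-2-en-1-one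
Conditions: Cl3CCOCl, Zn(Cu), Et2O–DME, rt; used crude
Reagents that add atoms: trichloroacetyl chloride (as dichloroketene), ClC(=O)C(Cl)(Cl)Cl
Why: In this ketene–alkyne [2+2] cycloaddition the ynol ether carbon remote from oxygen bonds to the ketene carbonyl carbon, so methoxy ends at C3 and the silyloxymethyl group at C2, as in the dichloroketene route to cyclobutenones.

Step 4
Reactants: 6 2-{[(tert-butyldimethylsilyl)oxy]methyl}-4,4-dichloro-3-methoxycyclobut-2-en-1-one
Product: 7 2-{[(tert-butyldimethylsilyl)oxy]methyl}-3-methoxycyclobut-2-en-1-one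
Conditions: Zn dust, AcOH, TMEDA, EtOH, 0 °C → rt
Reagents that add atoms: none
Why: Reductive dechlorination of the α,α-dichloro ketone proceeds through zinc enolates protonated by acetic acid, and the TMEDA buffer should spare the vinylogous ester and the silyl ether.

Step 5
Reactants: 8 prenyl bromide; 9 ethynylmagnesium bromide
Product: 10 5-methylhex-4-en-1-yne
Conditions: CuCl (5 mol %), THF, 0 → 45 °C; fractional distillation
Reagents that add atoms: none
Why: Copper-catalysed coupling of an alkynyl Grignard reagent with an allylic bromide should take place at the unhindered primary carbon (SN2) to give the skipped enyne.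

Step 6
Reactants: 10 5-methylhex-4-en-1-yne
Product: 13 triisopropyl[(5-methylhex-4-en-1-yn-1-yl)oxy]silane, via lithium 5-methylhex-4-en-1-yn-1-ide 11 (not isolated), via lithium 5-methylhex-4-en-1-yn-1-olate 12 (not isolated)
Conditions: n-BuLi, THF, −78 °C; LiOOt-Bu (from t-BuOOH and LiHMDS), −78 → 0 °C; TIPSOTf, −78 → 0 °C
Reagents that add atoms: tert-butyl hydroperoxide, CC(C)(C)OO; triisopropylsilyl triflate, CC(C)[Si](C(C)C)(C(C)C)OS(=O)(=O)C(F)(F)F
Why: The lithium acetylide is oxidised by lithium tert-butyl peroxide to the lithium ynolate, which the bulky silyl triflate traps on oxygen (Julia ynolate route to siloxyalkynes), and this nucleophilic peroxide does not epoxidise the trisubstituted alkene.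

Step 7
Reactants: 7 2-{[(tert-butyldimethylsilyl)oxy]methyl}-3-methoxycyclobut-2-en-1-one; 13 triisopropyl[(5-methylhex-4-en-1-yn-1-yl)oxy]silane
Product: 18 4-{[(tert-butyldimethylsilyl)oxy]methyl}-5-methoxy-2-(3-methylbut-2-en-1-yl)-3-[(triisopropylsilyl)oxy]phenol, via vinylketene 14 (not isolated), via 4-vinylcyclobutenone 15 (not isolated), via dienylketene 16 (not isolated), via cyclohexadienone 17 (not isolated)
Conditions: 7 added slowly to 13 (1.5 equiv), degassed toluene, 100–110 °C, sealed vessel
Reagents that add atoms: none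
Why: Thermal 4π electrocyclic opening of 7 breaks the C1–C4 bond and gives vinylketene 14, and the prenyl-bearing carbon of 13 bonds to the ketene carbonyl carbon while its oxygen-bearing carbon bonds to the ketene α-carbon in a [2+2] cycloaddition to give 15. A second 4π opening gives dienylketene 16, and a thermally allowed disrotatory 6π electrocyclisation joins the ketene carbon to the methylene terminus (the C4'–C5' bond), closing the six-membered carbocycle as dienone 17, which tautomerises to phenol 18. The closest known reaction type is the Danheiser benzannulation of cyclobutenones with siloxyalkynes to resorcinol monosilyl ethers; the 3-methoxy group, which supplies the third oxygen, is the unusual element because it slows the first ring opening. No stereocentre is formed. The step needs a single orientation in the ketene–alkyne union, which the polarisation of the silyl ynol ether secures, so that prenyl lies between the free 4'-OH and the 2'-OTIPS and the only unsubstituted carbon, C5', is ortho to the free hydroxyl. Slow addition of 7 to excess 13 should keep the vinylketene from acylating the product phenol.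

Step 8
Reactants: 19 3-pentanone
Product: 20 (Z)-trimethyl(pent-2-en-3-yloxy)silane
Conditions: TMSOTf, Et3N, Et2O, 0 °C; distillation
Reagents that add atoms: trimethylsilyl triflate, C[Si](C)(C)OS(=O)(=O)C(F)(F)F
Why: Soft enolisation and O-silylation of a symmetrical ketone gives the silyl enol ether, whose double-bond geometry (Z expected) does not matter for the next step.

Step 9
Reactants: 20 (Z)-trimethyl(pent-2-en-3-yloxy)silane; 21 malonyl dichloride
Product: 23 6-ethyl-4-hydroxy-5-methyl-2H-pyran-2-one, via 4-methyl-3,5-dioxoheptanoyl chloride 22 (not isolated)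
Conditions: Et2O, −78 °C → rt; crystallisation
Reagents that add atoms: none
Why: One acyl chloride of malonyl dichloride C-acylates the silyl enol ether and the enol oxygen of the resulting diketo acid chloride closes the lactone (Effenberger synthesis of 4-hydroxy-2-pyrones).

Step 10
Reactants: 18 4-{[(tert-butyldimethylsilyl)oxy]methyl}-5-methoxy-2-(3-methylbut-2-en-1-yl)-3-[(triisopropylsilyl)oxy]phenol; 24 (R)-2-methylbutanoic acid
Product: 25 4-{[(tert-butyldimethylsilyl)oxy]methyl}-5-methoxy-2-(3-methylbut-2-en-1-yl)-3-[(triisopropylsilyl)oxy]phenyl (2R)-2-methylbutanoate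
Conditions: DCC, DMAP (cat.), CH2Cl2, 0 °C → rt
Reagents that add atoms: none
Why: Steglich esterification of the only free phenol uses carbodiimide activation and so avoids the acid chloride and ketene pathway that could racemise the α-stereocentre, which is carried in from 24 unchanged.

Step 11
Reactants: 25 4-{[(tert-butyldimethylsilyl)oxy]methyl}-5-methoxy-2-(3-methylbut-2-en-1-yl)-3-[(triisopropylsilyl)oxy]phenyl (2R)-2-methylbutanoate
Product: 26 (2R)-1-[3-{[(tert-butyldimethylsilyl)oxy]methyl}-6-hydroxy-2-methoxy-5-(3-methylbut-2-en-1-yl)-4-[(triisopropylsilyl)oxy]phenyl]-2-methylbutan-1-one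
Conditions: hν (254 nm, quartz), degassed cyclohexane, rt; run to partial conversion, phenol 18 from cage escape recycled through step 10
Reagents that add atoms: none
Why: In this photo-Fries rearrangement the ArO–C(O) bond homolyses and the acyl radical recombines in the solvent cage at C5', the only unsubstituted ortho or para carbon, then tautomerises to the hydrogen-bonded o-hydroxy ketone; the α-stereocentre should be kept because recombination outruns decarbonylation.

Step 12
Reactants: 26 (2R)-1-[3-{[(tert-butyldimethylsilyl)oxy]methyl}-6-hydroxy-2-methoxy-5-(3-methylbut-2-en-1-yl)-4-[(triisopropylsilyl)oxy]phenyl]-2-methylbutan-1-one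
Product: 27 (2R)-1-[4,6-dihydroxy-3-(hydroxymethyl)-2-methoxy-5-(3-methylbut-2-en-1-yl)phenyl]-2-methylbutan-1-one
Conditions: TBAF (2.5 equiv), AcOH (2.5 equiv), THF, 0 °C; used without delay
Reagents that add atoms: none
Why: Fluoride cleaves both the aryl triisopropylsilyl ether and the primary silyl ether (silyl ether deprotection), and the acetic acid buffer should keep the medium from enolising the α-branched ketone.

Step 13
Reactants: 27 (2R)-1-[4,6-dihydroxy-3-(hydroxymethyl)-2-methoxy-5-(3-methylbut-2-en-1-yl)phenyl]-2-methylbutan-1-one; 23 6-ethyl-4-hydroxy-5-methyl-2H-pyran-2-one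
Product: 29 3-{[2,4-dihydroxy-6-methoxy-3-(3-methylbut-2-en-1-yl)-5-[(2R)-2-methylbutanoyl]phenyl]methyl}-6-ethyl-4-hydroxy-5-methyl-2H-pyran-2-one, via o-quinone methide 28 (not isolated)
Conditions: 23 (2 equiv), 1,4-dioxane, 90 °C
Reagents that add atoms: none
Why: Thermal dehydration of the o-hydroxybenzyl alcohol gives the o-quinone methide, which the nucleophilic C3 of the 4-hydroxypyrone captures by conjugate addition with rearomatisation (o-quinone methide Michael reaction); the fully substituted benzene ring cannot alkylate itself and the stereocentre is not touched.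

**Compound list**

1 | trichloroethylene | ClC=C(Cl)Cl | starting material
2 | (E)-1,2-dichloro-1-methoxyethene | CO/C(Cl)=C\Cl | intermediate
3 | lithium methoxyacetylide | [Li]C#COC | intermediate
4 | lithium 3-methoxyprop-2-yn-1-olate | [Li]OCC#COC | intermediate
5 | tert-butyl[(3-methoxyprop-2-yn-1-yl)oxy]dimethylsilane | COC#CCO[Si](C)(C)C(C)(C)C | intermediate
6 | 2-{[(tert-butyldimethylsilyl)oxy]methyl}-4,4-dichloro-3-methoxycyclobut-2-en-1-one | O=C1C(CO[Si](C)(C)C(C)(C)C)=C(OC)C1(Cl)Cl | intermediate
7 | 2-{[(tert-butyldimethylsilyl)oxy]methyl}-3-methoxycyclobut-2-en-1-one | O=C1CC(OC)=C1CO[Si](C)(C)C(C)(C)C | intermediate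
8 | prenyl bromide (1-bromo-3-methylbut-2-ene) | CC(C)=CCBr | starting material
9 | ethynylmagnesium bromide | C#C[Mg]Br | starting material
10 | 5-methylhex-4-en-1-yne | CC(C)=CCC#C | intermediate
11 | lithium 5-methylhex-4-en-1-yn-1-ide | CC(C)=CCC#C[Li] | intermediate
12 | lithium 5-methylhex-4-en-1-yn-1-olate (lithium ynolate) | CC(C)=CCC#CO[Li] | intermediate
13 | triisopropyl[(5-methylhex-4-en-1-yn-1-yl)oxy]silane | CC(C)=CCC#CO[Si](C(C)C)(C(C)C)C(C)C | intermediate
14 | 2-{[(tert-butyldimethylsilyl)oxy]methyl}-3-methoxybuta-1,3-dien-1-one (vinylketene) | O=C=C(CO[Si](C)(C)C(C)(C)C)C(OC)=C | intermediate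
15 | 4-{[(tert-butyldimethylsilyl)oxy]methyl}-4-(1-methoxyethenyl)-2-(3-methylbut-2-en-1-yl)-3-[(triisopropylsilyl)oxy]cyclobut-2-en-1-one (racemic) | O=C1C(CC=C(C)C)=C(O[Si](C(C)C)(C(C)C)C(C)C)C1(CO[Si](C)(C)C(C)(C)C)C(OC)=C | intermediate
16 | 4-{[(tert-butyldimethylsilyl)oxy]methyl}-5-methoxy-2-(3-methylbut-2-en-1-yl)-3-[(triisopropylsilyl)oxy]hexa-1,3,5-trien-1-one (dienylketene; ketene and methoxyvinyl groups cis) | O=C=C(CC=C(C)C)/C(O[Si](C(C)C)(C(C)C)C(C)C)=C(/CO[Si](C)(C)C(C)(C)C)C(OC)=C | intermediate
17 | 4-{[(tert-butyldimethylsilyl)oxy]methyl}-5-methoxy-2-(3-methylbut-2-en-1-yl)-3-[(triisopropylsilyl)oxy]cyclohexa-2,4-dien-1-one | O=C1CC(OC)=C(CO[Si](C)(C)C(C)(C)C)C(O[Si](C(C)C)(C(C)C)C(C)C)=C1CC=C(C)C | intermediate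
18 | 4-{[(tert-butyldimethylsilyl)oxy]methyl}-5-methoxy-2-(3-methylbut-2-en-1-yl)-3-[(triisopropylsilyl)oxy]phenol | Oc1cc(OC)c(CO[Si](C)(C)C(C)(C)C)c(O[Si](C(C)C)(C(C)C)C(C)C)c1CC=C(C)C | intermediate
19 | 3-pentanone | CCC(=O)CC | starting material
20 | (Z)-trimethyl(pent-2-en-3-yloxy)silane | C/C=C(/CC)O[Si](C)(C)C | intermediate
21 | malonyl dichloride | ClC(=O)CC(=O)Cl | starting material
22 | 4-methyl-3,5-dioxoheptanoyl chloride (racemic) | CCC(=O)C(C)C(=O)CC(=O)Cl | intermediate
23 | 6-ethyl-4-hydroxy-5-methyl-2H-pyran-2-one | CCc1oc(=O)cc(O)c1C | intermediate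
24 | (R)-2-methylbutanoic acid | OC(=O)[C@H](C)CC | starting material
25 | 4-{[(tert-butyldimethylsilyl)oxy]methyl}-5-methoxy-2-(3-methylbut-2-en-1-yl)-3-[(triisopropylsilyl)oxy]phenyl (2R)-2-methylbutanoate | CC(C)=CCc1c(OC(=O)[C@H](C)CC)cc(OC)c(CO[Si](C)(C)C(C)(C)C)c1O[Si](C(C)C)(C(C)C)C(C)C | intermediate
26 | (2R)-1-[3-{[(tert-butyldimethylsilyl)oxy]methyl}-6-hydroxy-2-methoxy-5-(3-methylbut-2-en-1-yl)-4-[(triisopropylsilyl)oxy]phenyl]-2-methylbutan-1-one | CC(C)=CCc1c(O)c(C(=O)[C@H](C)CC)c(OC)c(CO[Si](C)(C)C(C)(C)C)c1O[Si](C(C)C)(C(C)C)C(C)C | intermediate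
27 | (2R)-1-[4,6-dihydroxy-3-(hydroxymethyl)-2-methoxy-5-(3-methylbut-2-en-1-yl)phenyl]-2-methylbutan-1-one | CC(C)=CCc1c(O)c(C(=O)[C@H](C)CC)c(OC)c(CO)c1O | intermediate
28 | 3-hydroxy-5-methoxy-6-methylidene-2-(3-methylbut-2-en-1-yl)-4-[(2R)-2-methylbutanoyl]cyclohexa-2,4-dien-1-one (o-quinone methide) | C=C1C(=O)C(CC=C(C)C)=C(O)C(C(=O)[C@H](C)CC)=C1OC | intermediate
29 | 3-{[2,4-dihydroxy-6-methoxy-3-(3-methylbut-2-en-1-yl)-5-[(2R)-2-methylbutanoyl]phenyl]methyl}-6-ethyl-4-hydroxy-5-methyl-2H-pyran-2-one | CCc1oc(=O)c(Cc2c(O)c(CC=C(C)C)c(O)c(C(=O)[C@H](C)CC)c2OC)c(O)c1C | target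

**Step count**

Total: 13 steps. Longest linear sequence: 9 steps (1, 2, 3, 4, 7, 10, 11, 12, 13).

**Steps most likely to fail**

Step 7. The first ring opening of the vinylogous ester 7 may be too slow at temperatures that 13 tolerates, so that silyl migration in the siloxyalkyne or oligomerisation of the ketene outruns the cycloaddition.
Fallback, setting out from 13 and coming back at 18: the same vinylketene 14 is made at room temperature by photochemical Wolff rearrangement, the diazo ketone variant of this benzannulation.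
1-Methoxyvinyllithium (methyl vinyl ether, t-BuLi, THF) is added to commercial 3-[(tert-butyldimethylsilyl)oxy]propanal to give 5-[(tert-butyldimethylsilyl)oxy]-2-methoxypent-1-en-3-ol F1.
Dess–Martin oxidation gives 5-[(tert-butyldimethylsilyl)oxy]-2-methoxypent-1-en-3-one F2.
Detrifluoroacetylative diazo transfer (LiHMDS, CF3CO2CH2CF3, −78 °C; then MsN3, Et3N, MeCN) passes through 4-{[(tert-butyldimethylsilyl)oxy]methyl}-6,6,6-trifluoro-2-methoxyhex-1-ene-3,5-dione F3 to 5-[(tert-butyldimethylsilyl)oxy]-4-diazo-2-methoxypent-1-en-3-one F4.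
Irradiation of F4 with 13 in CH2Cl2 at rt, then warming to 80 °C, should give 14 by vinyl migration and then 18 by the same cascade.

Step 11. The radical pair may escape the solvent cage (returning phenol 18), the acyl radical may lose CO, the prenyl alkene may react under the light, and the absorbing product may stall conversion.
Fallback, setting out from 18 and coming back at 26: directed ortho-metalation places the acyl group at C5', the one ring C–H, which lies between two oxygens.
MOMCl and i-Pr2NEt in CH2Cl2 convert 18 into tert-butyl{[2-methoxy-4-(methoxymethoxy)-5-(3-methylbut-2-en-1-yl)-6-[(triisopropylsilyl)oxy]phenyl]methoxy}dimethylsilane F5.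
n-BuLi and TMEDA in THF (−78 → 0 °C) give the C5' aryllithium F6.
F6 is quenched at −78 °C with (R)-N-methoxy-N,2-dimethylbutanamide F7, made from 24 with MeNHOMe·HCl and DCC.
This gives the MOM-protected ketone (2R)-1-[3-{[(tert-butyldimethylsilyl)oxy]methyl}-2-methoxy-6-(methoxymethoxy)-5-(3-methylbut-2-en-1-yl)-4-[(triisopropylsilyl)oxy]phenyl]-2-methylbutan-1-one F8.
ZnBr2 and n-PrSH in CH2Cl2 at 0 °C remove the MOM group next to the carbonyl and should give 26.

Step 3. Zinc chloride formed during ketene generation may decompose the ynol ether or the silyl ether, and the allylic gem-dichloride 6 may ionise and hydrolyse on work-up.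
Fallback, setting out from 5 and coming back at 7: gaseous ketene (from cracking of acetone or diketene) is passed into 5 in CH2Cl2 at 0 °C.
The thermal [2+2] cycloaddition with the same orientation gives 7 directly, with no zinc salts present; 6 is never formed and step 4 falls away.

**Further compounds**

F1 | step 7 | 5-[(tert-butyldimethylsilyl)oxy]-2-methoxypent-1-en-3-ol (racemic) | C=C(OC)C(O)CCO[Si](C)(C)C(C)(C)C
F2 | step 7 | 5-[(tert-butyldimethylsilyl)oxy]-2-methoxypent-1-en-3-one | C=C(OC)C(=O)CCO[Si](C)(C)C(C)(C)C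
F3 | step 7 | 4-{[(tert-butyldimethylsilyl)oxy]methyl}-6,6,6-trifluoro-2-methoxyhex-1-ene-3,5-dione (racemic) | C=C(OC)C(=O)C(CO[Si](C)(C)C(C)(C)C)C(=O)C(F)(F)F
F4 | step 7 | 5-[(tert-butyldimethylsilyl)oxy]-4-diazo-2-methoxypent-1-en-3-one | C=C(OC)C(=O)C(=[N+]=[N-])CO[Si](C)(C)C(C)(C)C
F5 | step 11 | tert-butyl{[2-methoxy-4-(methoxymethoxy)-5-(3-methylbut-2-en-1-yl)-6-[(triisopropylsilyl)oxy]phenyl]methoxy}dimethylsilane | CC(C)=CCc1c(OCOC)cc(OC)c(CO[Si](C)(C)C(C)(C)C)c1O[Si](C(C)C)(C(C)C)C(C)C
F6 | step 11 | C5' aryllithium of F5 | CC(C)=CCc1c(OCOC)c([Li])c(OC)c(CO[Si](C)(C)C(C)(C)C)c1O[Si](C(C)C)(C(C)C)C(C)C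
F7 | step 11 | (R)-N-methoxy-N,2-dimethylbutanamide | CON(C)C(=O)[C@H](C)CC
F8 | step 11 | (2R)-1-[3-{[(tert-butyldimethylsilyl)oxy]methyl}-2-methoxy-6-(methoxymethoxy)-5-(3-methylbut-2-en-1-yl)-4-[(triisopropylsilyl)oxy]phenyl]-2-methylbutan-1-one | CC(C)=CCc1c(OCOC)c(C(=O)[C@H](C)CC)c(OC)c(CO[Si](C)(C)C(C)(C)C)c1O[Si](C(C)C)(C(C)C)C(C)C
F0 | step 3 | none | none
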